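**Plan**

Ring B is numbered as the benzoic acid: C1 carboxyl, C2 hydroxyl, C3 H, C4 acyloxy, C5 H, C6 pentyl. The target has no stereocentre, so only regiochemistry has to be controlled.
The retrosynthesis first cuts the aryl ester C(=O)–O bond between ring A and O4 of ring B, then opens ring B along C1–C6, C1–C2, C3–C4 and C4–C5.
The enabling feature is ring B itself: two meta oxygens of unequal role (free OH at C2, acylated O at C4) flank C3–H, with the carboxyl at C1 and the pentyl at C6. This pattern maps onto a ketene carbonyl (C4), a silyl ynol ether (C2, C3) and an ester-bearing alkenyl unit (C1, C6, C5).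
Forward: heptanal is methylenated and joined to benzyl diazoacetate to give the unsaturated diazo keto ester, and acetylene is converted into a silyloxyalkyne. The two are merged by photochemical Wolff rearrangement, [2+2] cycloaddition and electrocyclic opening and closure, which forms ring B with O4 free and O2 silylated.
The ring A acid, made from olivetol by methylation, formylation and oxidation, is then esterified onto O4; desilylation and hydrogenolysis of the benzyl ester finish the synthesis.

Key step: step 4

**Route**

Step 1
Reactants: 1 heptanal
Product: 2 2-methylideneheptanal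
Conditions: 37% aq. CH2O, pyrrolidine (10 mol%), EtCO2H (10 mol%), i-PrOH, 45 °C
Reagents that add atoms: formaldehyde, C=O
Why: Amine/acid-catalysed Mannich condensation with formaldehyde followed by elimination of the amine (organocatalytic α-methylenation of aldehydes) is well established for linear aldehydes and should stop at the 2-alkylacrolein.

Step 2
Reactants: 2 2-methylideneheptanal; 3 benzyl diazoacetate
Product: 5 benzyl 2-diazo-4-methylidene-3-oxononanoate, via diazo carbinol 4 (not isolated)
Conditions: DBU (20 mol%), DMSO, rt; then IBX (2-iodoxybenzoic acid), rt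
Reagents that add atoms: none
Why: The DBU-catalysed aldol-type addition of a diazoacetate C–H to an aldehyde carbonyl, established for aldehydes including enals, should outpace dipolar cycloaddition to the alkene, and IBX then oxidises the allylic diazo carbinol in the same pot without harming the diazo group.

Step 3
Reactants: 6 acetylene; 7 triisopropylsilyl trifluoromethanesulfonate
Product: 10 (triisopropylsilyloxy)ethyne, via lithium acetylide 8 (not isolated), via lithium ethynolate 9 (not isolated)
Conditions: n-BuLi, THF, −78 °C; t-BuOOLi (from t-BuOOH, LiN(SiMe3)2), −78 to 0 °C; then 7, −78 to 0 °C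
Reagents that add atoms: tert-butyl hydroperoxide, CC(C)(C)OO
Why: Oxidation of a lithium acetylide with lithium tert-butyl peroxide to the ynolate and O-silylation with a bulky silyl triflate is the general route to triisopropylsiloxyalkynes; the monolithium acetylide is kept cold under excess acetylene to limit disproportionation, and the large oxophilic electrophile should steer silylation to oxygen.

Step 4
Reactants: 5 benzyl 2-diazo-4-methylidene-3-oxononanoate; 10 (triisopropylsilyloxy)ethyne
Product: 15 benzyl 4-hydroxy-6-pentyl-2-(triisopropylsilyloxy)benzoate, via vinylketene 11 (not isolated), via vinylcyclobutenone 12 (not isolated), via dienylketene 13 (not isolated), via cyclohexadienone 14 (not isolated)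
Conditions: 10 (2.5 equiv), hν (300 nm), degassed ClCH2CH2Cl, 20 °C; then 80 °C
Reagents that add atoms: none
Why: Proposed new method: photolysis expels N2 from 5 and the alkenyl group shifts to the carbene carbon (Wolff rearrangement, forming C1–C6) to give the benzyloxycarbonyl vinylketene 11, whose ketene carbonyl carbon is attacked by the electron-rich CH terminus of 10, so that a [2+2] cycloaddition (C3–C4 and C1–C2) should deliver the 3-siloxy-4-alkenylcyclobutenone 12. At 80 °C 12 opens by a reversible four-electron conrotatory electrocyclic cleavage to the dienylketene 13, and ring B closes by a thermal disrotatory six-electron electrocyclisation between the ketene carbon and the methylidene carbon (C4–C5), after which the dienone 14 tautomerises irreversibly to the phenol. The closest known reaction type is the Danheiser benzannulation of α,β-unsaturated α-diazo ketones with siloxyalkynes under photochemical Wolff conditions; what is new is the ester on the diazo carbon, which makes the intermediate an alkoxycarbonyl(vinyl)ketene. No stereocentre survives, because the quaternary carbon of racemic 12 becomes aromatic C1. The step needs addition of the alkyne CH to the ketene carbonyl, which the polarisation of the ynol ether secures and which places the free hydroxyl at C4 and the silyl ether at C2; it also needs [2+2] addition to outrun hetero-[4+2] addition through the ester carbonyl, which should hold because an ester carbonyl is a far poorer oxadiene terminus than a ketone carbonyl, while a ring opening with the wrong sense of rotation is corrected because the opening is reversible and aromatisation is not.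

Step 5
Reactants: 16 olivetol
Product: 17 1,3-dimethoxy-5-pentylbenzene
Conditions: MeI, K2CO3, acetone, reflux
Reagents that add atoms: iodomethane, CI
Why: Williamson O-methylation of both phenols with iodomethane and carbonate is routine and leaves no free hydroxyl on ring A.

Step 6
Reactants: 17 1,3-dimethoxy-5-pentylbenzene
Product: 19 2,4-dimethoxy-6-pentylbenzaldehyde, via aryl iminium salt 18 (not isolated)
Conditions: POCl3, DMF, 0 to 70 °C; then H2O
Reagents that add atoms: N,N-dimethylformamide, CN(C)C=O; water, O
Why: Vilsmeier–Haack formylation of 5-alkylresorcinol dimethyl ethers takes place mainly para to one methoxy group and ortho to the other, next to the alkyl chain, and hydrolysis of the iminium salt should give the aldehyde with the ring A substitution pattern.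

Step 7
Reactants: 19 2,4-dimethoxy-6-pentylbenzaldehyde
Product: 20 2,4-dimethoxy-6-pentylbenzoic acid
Conditions: NaClO2, NaH2PO4, 2-methyl-2-butene, t-BuOH/H2O, rt
Reagents that add atoms: sodium chlorite, [Na+].[O-]Cl=O
Why: Pinnick chlorite oxidation converts the hindered aryl aldehyde into the acid in a mildly acidic buffer, and 2-methyl-2-butene traps hypochlorous acid so that the electron-rich ring is not chlorinated.

Step 8
Reactants: 15 benzyl 4-hydroxy-6-pentyl-2-(triisopropylsilyloxy)benzoate; 20 2,4-dimethoxy-6-pentylbenzoic acid
Product: 22 benzyl 4-[(2,4-dimethoxy-6-pentylbenzoyl)oxy]-6-pentyl-2-(triisopropylsilyloxy)benzoate, via mixed trifluoroacetic anhydride 21 (not isolated)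
Conditions: (CF3CO)2O, toluene, 0 °C to rt
Reagents that add atoms: none
Why: Activation of the electron-rich 2,6-disubstituted acid as its mixed trifluoroacetic anhydride, which acylates phenols through an acylium-like species, is the standard depside esterification, and the only free hydroxyl it meets is the one at C4 of 15.

Step 9
Reactants: 22 benzyl 4-[(2,4-dimethoxy-6-pentylbenzoyl)oxy]-6-pentyl-2-(triisopropylsilyloxy)benzoate
Product: 23 benzyl 4-[(2,4-dimethoxy-6-pentylbenzoyl)oxy]-2-hydroxy-6-pentylbenzoate
Conditions: Bu4NF, AcOH, THF, 0 °C
Reagents that add atoms: none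
Why: Fluoride cleaves the aryl silyl ether (silyl deprotection), and acetic acid protonates the phenoxide at once so that neither the aryl ester linkage nor the benzyl ester should be attacked.

Step 10
Reactants: 23 benzyl 4-[(2,4-dimethoxy-6-pentylbenzoyl)oxy]-2-hydroxy-6-pentylbenzoate
Product: 24 4-[(2,4-dimethoxy-6-pentylbenzoyl)oxy]-2-hydroxy-6-pentylbenzoic acid
Conditions: H2 (1 atm), 10% Pd/C, EtOAc, rt
Reagents that add atoms: none
Why: Hydrogenolysis of the benzylic C–O bond over palladium frees the carboxylic acid under neutral conditions at room temperature, which spares the aryl ester and methyl ethers and avoids decarboxylation of the 2-hydroxybenzoic acid.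

**Compound list**

1 | heptanal | CCCCCCC=O | starting material
2 | 2-methylideneheptanal | C=C(CCCCC)C=O | intermediate
3 | benzyl diazoacetate | [N-]=[N+]=CC(=O)OCc1ccccc1 | starting material
4 | benzyl 2-diazo-3-hydroxy-4-methylidenenonanoate (racemic, not isolated) | C=C(CCCCC)C(O)C(=[N+]=[N-])C(=O)OCc1ccccc1 | intermediate
5 | benzyl 2-diazo-4-methylidene-3-oxononanoate | C=C(CCCCC)C(=O)C(=[N+]=[N-])C(=O)OCc1ccccc1 | intermediate
6 | acetylene | C#C | starting material
7 | triisopropylsilyl trifluoromethanesulfonate | CC(C)[Si](C(C)C)(C(C)C)OS(=O)(=O)C(F)(F)F | starting material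
8 | lithium acetylide (not isolated) | [Li+].[C-]#C | intermediate
9 | lithium ethynolate (not isolated) | [Li+].[O-]C#C | intermediate
10 | (triisopropylsilyloxy)ethyne | C#CO[Si](C(C)C)(C(C)C)C(C)C | intermediate
11 | benzyl 3-methylidene-2-(oxomethylidene)octanoate (not isolated) | C=C(CCCCC)C(=C=O)C(=O)OCc1ccccc1 | intermediate
12 | benzyl 1-(hept-1-en-2-yl)-4-oxo-2-(triisopropylsilyloxy)cyclobut-2-ene-1-carboxylate (racemic, not isolated) | O=C1C=C(O[Si](C(C)C)(C(C)C)C(C)C)C1(C(=C)CCCCC)C(=O)OCc1ccccc1 | intermediate
13 | benzyl (2Z)-2-(hept-1-en-2-yl)-5-oxo-3-(triisopropylsilyloxy)penta-2,4-dienoate (not isolated) | O=C=C/C(O[Si](C(C)C)(C(C)C)C(C)C)=C(\C(=C)CCCCC)C(=O)OCc1ccccc1 | intermediate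
14 | benzyl 4-oxo-2-pentyl-6-(triisopropylsilyloxy)cyclohexa-1,5-diene-1-carboxylate (not isolated) | O=C1C=C(O[Si](C(C)C)(C(C)C)C(C)C)C(C(=O)OCc2ccccc2)=C(CCCCC)C1 | intermediate
15 | benzyl 4-hydroxy-6-pentyl-2-(triisopropylsilyloxy)benzoate | CCCCCc1cc(O)cc(O[Si](C(C)C)(C(C)C)C(C)C)c1C(=O)OCc1ccccc1 | intermediate
16 | olivetol (5-pentylbenzene-1,3-diol) | CCCCCc1cc(O)cc(O)c1 | starting material
17 | 1,3-dimethoxy-5-pentylbenzene | CCCCCc1cc(OC)cc(OC)c1 | intermediate
18 | N-[(2,4-dimethoxy-6-pentylphenyl)methylidene]-N-methylmethanaminium dichlorophosphate (not isolated) | CCCCCc1cc(OC)cc(OC)c1C=[N+](C)C.[O-]P(=O)(Cl)Cl | intermediate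
19 | 2,4-dimethoxy-6-pentylbenzaldehyde | CCCCCc1cc(OC)cc(OC)c1C=O | intermediate
20 | 2,4-dimethoxy-6-pentylbenzoic acid | CCCCCc1cc(OC)cc(OC)c1C(=O)O | intermediate
21 | 2,4-dimethoxy-6-pentylbenzoic trifluoroacetic anhydride (not isolated) | CCCCCc1cc(OC)cc(OC)c1C(=O)OC(=O)C(F)(F)F | intermediate
22 | benzyl 4-[(2,4-dimethoxy-6-pentylbenzoyl)oxy]-6-pentyl-2-(triisopropylsilyloxy)benzoate | CCCCCc1cc(OC(=O)c2c(CCCCC)cc(OC)cc2OC)cc(O[Si](C(C)C)(C(C)C)C(C)C)c1C(=O)OCc1ccccc1 | intermediate
23 | benzyl 4-[(2,4-dimethoxy-6-pentylbenzoyl)oxy]-2-hydroxy-6-pentylbenzoate | CCCCCc1cc(OC(=O)c2c(CCCCC)cc(OC)cc2OC)cc(O)c1C(=O)OCc1ccccc1 | intermediate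
24 | 4-[(2,4-dimethoxy-6-pentylbenzoyl)oxy]-2-hydroxy-6-pentylbenzoic acid | CCCCCc1cc(OC(=O)c2c(CCCCC)cc(OC)cc2OC)cc(O)c1C(=O)O | target

**Step count**

Total steps: 10. Longest linear sequence: 6 steps (heptanal through steps 1, 2, 4, 8, 9, 10; equally olivetol through steps 5, 6, 7, 8, 9, 10).

**Steps most likely to fail**

Step 4. The ester-substituted ketene may be captured by the alkyne through its ester carbonyl in a hetero-[4+2] addition instead of [2+2] addition at the C=C bond. The cyclobutenone may also open with the ester turned inward and then close onto oxygen, and the new phenol may be acylated by unconsumed ketene. The fallback uses known chemistry only, sets out from olivetol 16 and comes back at 23. Carboxylation of 16 with MeOMgOCO2Me (methyl magnesium carbonate) in DMF at 120 °C should give 2,4-dihydroxy-6-pentylbenzoic acid F1. Alkylation of its carboxylate with benzyl bromide and KHCO3 in DMF should give benzyl 2,4-dihydroxy-6-pentylbenzoate F2. Coupling of F2 with acid 20 and (CF3CO)2O in toluene should acylate only the C4 hydroxyl, because the C2 hydroxyl is held in a hydrogen bond to the ester carbonyl. This gives 23, and step 10 follows.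

Step 3. Monolithium acetylide may disproportionate to the dilithium salt and be over-oxidised while the peroxide reaction warms, and the unsubstituted ynolate may be silylated at carbon instead of oxygen. The fallback sets out from silyl triflate 7 and comes back at 10. Commercial 3-phenylisoxazole is lithiated at C5 with n-BuLi in THF at −78 °C to (3-phenyl-1,2-oxazol-5-yl)lithium F3, which should fragment by cycloreversion into benzonitrile and lithium ethynolate 9. The ynolate is then free of peroxide, alkoxide and acetylide, so one equivalent of 7 can be added at −78 °C to form 10, which is separated from benzonitrile by distillation. This answers the generation problem only; silylation at carbon remains possible.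

Step 8. Acyl transfer from the doubly ortho-substituted acyl donor may be slow, so that trifluoroacetylation of the phenol and acid-promoted loss of the silyl ether compete. The fallback sets out from 17 and comes back at 22, and brings in the ester carbonyl as carbon monoxide instead of as a preformed acid. Iodination of 17 with N-iodosuccinimide in MeCN should give 2-iodo-1,5-dimethoxy-3-pentylbenzene F4, at the same ring position as the formylation. Aryloxycarbonylation of F4 with phenol 15 (Pd(OAc)2, Xantphos, CO 1 atm, Et3N, toluene, 80 °C) should then form aryl ester 22 under basic conditions that leave the silyl ether intact, and steps 9 and 10 follow.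

**Further compounds**

F1 | step 4 | 2,4-dihydroxy-6-pentylbenzoic acid | CCCCCc1cc(O)cc(O)c1C(=O)O
F2 | step 4 | benzyl 2,4-dihydroxy-6-pentylbenzoate | CCCCCc1cc(O)cc(O)c1C(=O)OCc1ccccc1
F3 | step 3 | (3-phenyl-1,2-oxazol-5-yl)lithium | [Li]c1cc(-c2ccccc2)no1
F4 | step 8 | 2-iodo-1,5-dimethoxy-3-pentylbenzene | CCCCCc1cc(OC)cc(OC)c1I
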